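Before you repeat these flasks, decide to watch one number: XE divided by Q at the asked time, rather than the two yields apart. The share asked for, the selectivity, is that number over itself plus one.

| flask | J | X | remark | time |
|---|---|---|---|---|
| north | 0.016 M | 2 equiv | run made earlier |  |
| north-east | 0.029 M | 2 equiv | run made earlier |  |
| south | 0.060 M | 2 equiv | run made earlier |  |
| oak | 0.020 M | 2.00 equiv |  | 6.0 h |
| birch | 0.030 M | 2.00 equiv |  | 6.0 h |
| alder | 0.050 M | 2.00 equiv |  | 6.0 h |

| run | time / h | XE / % | Q / % | J / % |
|---|---|---|---|---|
| north | 0.833 | 1.0 | 1.2 | 39.6 |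
| north | 1.50 | 3.0 | 0.4 | 19.1 |
| north | 2.50 | 4.8 | 2.0 | 6.1 |
| north | 3.00 | 6.4 | 1.8 | 3.4 |
| north | 4.00 | 8.3 | 0.5 | 1.4 |
| north-east | 0.333 | 0.3 | 0.1 | 69.3 |
| north-east | 0.667 | 1.5 | 0.5 | 48.7 |
| north-east | 1.33 | 3.9 | 0.8 | 23.2 |
| north-east | 2.00 | 5.6 | 2.2 | 11.5 |
| north-east | 4.00 | 14.3 | 2.9 | 0.8 |
| south | 0.417 | 1.3 | 0.8 | 63.4 |
| south | 1.00 | 4.1 | 2.9 | 33.2 |
| south | 2.00 | 10.8 | 4.9 | 11.0 |
| south | 3.00 | 18.7 | 5.1 | 3.2 |
| south | 4.00 | 26.1 | 5.5 | 1.2 |

(standard deviation of a reading: 0.5 percentage points)

- percentages count the J that a species holds: one Q counts as two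
- on the list of suspects stand: J -> E; J + E -> Q; E -> Z; X + E -> XE
- "hardly changes" means that all values lie within two and a half points (for a concentration: within two and a half percent of the largest)

- share of XE in all that became XE or Q for oak, birch, alder, in this order
- how that number moves from the first to the last of them (rises, then falls / falls, then rises / hardly changes / falls all the way / rises all the way)

Reckon it from south, in fractions of the charge. Q needs J, and south has 1.2% of its J left at 4.00 h, so I take its Q there, 5.5%, as its value at 6.0 h. XE keeps climbing, and carrying the line through its readings at 2.00 h and 4.00 h on to 6.0 h gives 41.4%. That gives south 7.53, and this XE-per-Q number at the asked time makes its share 88.3%.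

Now turn the question round. For the share to rise out of the band of "hardly changes", that number would have to climb from 7.53 to 9.84 across the flasks, a factor of 1.31. At 4.00 h the readings give 4.75 in south and 4.93 in north-east, a factor of 1.04, although south holds twice the charge. With X at a fixed number of equivalents, the steps J + E and X + E should both grow with the charge, so it can fall out of their ratio. My reckoning therefore puts oak, birch and alder at the one share 88.3%.

Watch Q in oak, where I expect 1.83% of the charge: one reading off by 0.5 percentage points moves the share by 2.7 points, so average the late Q readings.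

The forecast gave 90%, 89.5% and 88.4%, a slight fall where I have one value, and its shape was hardly changes, on the ground that “Both XE and Q scale roughly with concentration”.

The flasks give 89.5%, 89.1% and 88.4%: hardly changes.

    J → E (k = 0.0180 min⁻¹)
    J + E → Q (k = 0.0180 M⁻¹ min⁻¹)
    E → Z (k = 4.30 × 10⁻⁴ min⁻¹)
    X + E → XE (k = 0.0160 M⁻¹ min⁻¹)

At 6.00 h, E still holds 71.4% of the charge in oak and 53.9% in alder. The XE-per-Q number comes to 8.52 in oak and 7.62 in alder, a factor of 1.12 against the 1.31 needed to leave the band.

Readings and results stem from a simulated flask for substances that don't exist; scatter was added.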